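At late times both earlier runs climb on a nearly straight line, so that line is where I start.

common to all: free monomer 0.086 M
- ash: initiator 1.6 mol%; run made earlier
- alder: initiator 8.3 mol%; run made earlier
- north-east: initiator 10 mol%; time 5.0 d
- north-west: initiator 2.5 mol%; time 5.0 d

| run | time / d | monomer in chains / % |
|---|---|---|
| ash | 0.417 | 2.0 |
| ash | 0.833 | 2.4 |
| ash | 1.25 | 3.6 |
| ash | 1.67 | 3.2 |
| ash | 2.00 | 3.7 |
| ash | 2.50 | 4.7 |
| alder | 0.208 | 4.2 |
| alder | 0.333 | 7.1 |
| alder | 0.500 | 8.6 |
| alder | 0.833 | 10.7 |
| alder | 1.67 | 16.3 |
| alder | 2.50 | 21.7 |

(scatter of a reading: 0.5 percentage points)

- which of the two ends with the longer chains by the average number of monomer units in a chain (chains begun, living or dead) ("neither" if they lie within 10%) (north-east / north-west / neither)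
- average number of monomer units in a chain (chains begun, living or dead) at the end, north-east
- average number of monomer units in a chain (chains begun, living or dead) at the end, north-west

I read the two tables against each other at equal times, dividing monomer in chains by the initiator loading. At 0.833 d this gives 1.50 for ash and 1.29 for alder, and at 2.50 d it gives 2.94 and 2.61. So alder's loading, 5.19 times ash's, leaves this ratio close to ash's in both rows. The ratio is monomer units per initiator, and it equals the average length if each initiator begins one chain. The runs do not show the chain count, so that is my assumption.

The same rows give a rate. I treat the free monomer fraction f as a first-order lag, a pseudo-first-order decay, with df/dt = −b·I·f, so f falls as exp(−b·I·t) and its time constant is 1/(b·I). Here I is the initiator loading and b is the growth constant. Alder's rows at 0.833 d and 2.50 d give a reading of b = 0.950 /d. Ash reads 0.894 /d, from a smaller rise than alder's, 2.3 percentage points against 11 points, with a scatter of 0.5 points on each reading.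

The time constant is therefore 10.5 d for north-east and 42.1 d for north-west. Starting from alder's ratio at 2.50 d and running on to 5.0 d, I reckon 41.8% in chains for north-east and 11.9% for north-west. That makes lengths of 4.18 and 4.77, so north-west is longer.

The forecast counts 0.65 chains per initiator where I count one, and it says north-west, with 6.3 for north-east and 7.6 for north-west, adding: “The chain count is the uncertain part”.

The flask gives 3.55 for north-east and 5.60 for north-west, so north-west is longer.

    free monomer + initiator → living end + monomer in chains (k = 4.50 × 10⁻⁴ /M/s)
    free monomer + living end → monomer in chains + living end, rate k2*[living end]*[free monomer] (k = 3.70 × 10⁻⁴ /M/s)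
    monomer in chains + living end → free monomer + living end, rate k3*[living end] as long as [monomer in chains] is above zero (k = 1.80 × 10⁻⁵ /s)
    initiator → spent initiator (k = 2.10 × 10⁻⁶ /s)

Carrying each time constant from the state at 2.50 d to 5.00 d gives 86.8% free monomer for north-west, and the flask holds 86.7%. For north-east it gives 59.5%, while the flask holds more than that, 66.5%. At 50.0 d free monomer stands at 56.6% in north-east and 58.2% in north-west.

All runs come from a simulation for substances that don't exist, noise included.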